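Birch, charged with more free base than oak, had lost more of its electrophile after 120 s: 30.2 % against 24.3 %. But [free base] had risen by a factor of 1.88, and the loss by a factor of 1.24.

| flask | electrophile | free base | protonated nucleophile | remark | time |
|---|---|---|---|---|---|
| oak | 0.050 M | 0.017 M | 0.055 M | run made earlier |  |
| birch | 0.050 M | 0.032 M | 0.055 M | run made earlier |  |
| Saturday's | 0.050 M | 0.0150 M | 0.0550 M |  | 3.0 min |
| Friday's | 0.050 M | 0.0220 M | 0.0550 M |  | 3.0 min |
| Tuesday's | 0.050 M | 0.0340 M | 0.0550 M |  | 3.0 min |

- oak (time / s: electrophile / %, target / %): 12.0: 99.1, 1.9; 30.0: 94.4, 2.7; 60.0: 88.1, 6.0; 90.0: 81.6, 7.6; 120: 75.7, 7.7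
- birch (time / s: electrophile / %, target / %): 10.0: 98.3, 1.2; 20.0: 96.4, 3.0; 40.0: 90.8, 5.1; 60.0: 84.3, 8.4; 120: 69.8, 11.3

(standard deviation of a reading: 0.5 percentage points)



1. part of the electrophile that has reacted at the end, Saturday's
2. part of the electrophile that has reacted at the end, Friday's
3. part of the electrophile that has reacted at the end, Tuesday's
4. what raising the concentration of free base from its lowest to its highest value here does to the part of the electrophile that has reacted (changes below 5 percentage points count as none) (it rises / it falls / no change)

Both losses had come nearly straight in time, so my bench rule was to run the line on. I scaled the loss with time and with [free base] raised to the power that these two runs gave: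

n = ln(loss in birch / loss in oak) / ln([free base] in birch / [free base] in oak) = 0.344

loss = 24.3 % × (time / 120 s) × ([free base] / 0.017 M)^n

At 3.0 min this gave 34.9 % for Saturday's, 39.8 % for Friday's and 46.3 % for Tuesday's.

A straight line knows nothing of the charge, so I counted turnovers:

N = loss × [electrophile] charged / [free base] charged

For Saturday's this came to 1.16, the turnover count, electrophile lost per free base charged. If each electrophile lost took one free base, that base would be the limiting reagent and the line would stop at one turnover, which for Saturday's is a loss of 30.0 %. Saturday's line crossed that border, so I expected its loss between the two figures. Friday's at 0.905 and Tuesday's at 0.680 stayed under it, so my own reckoning, which is not the forecast's, kept their lines.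

The forecast, a little below my lines for Friday's and Tuesday's, gave 31 %, 38 % and 45 %, said it rises, and noted that “Oak shows no clear stall, but this could trim the low-base run”.

The flask gave 32.0 % for Saturday's, 36.3 % for Friday's and 43.0 % for Tuesday's, and from lowest to highest free base it rises, by 11 percentage points. Saturday's count ended at 1.07 against my 1.16. It passed one, with 0.077 % of the free base left beside 68 % of the electrophile, so the loss crossed my border.

    2 nucleophile → homo dimer (k = 0.0710 M⁻¹ s⁻¹)
    acid set free + free base ⇌ salt of the base (K = 1.70 × 10⁶ M⁻¹, k = 4.70 M⁻¹ s⁻¹)
    nucleophile + acid set free ⇌ protonated nucleophile, settled at all times (K = 570 M⁻¹)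
    electrophile + nucleophile → acid set free + target (k = 0.150 M⁻¹ s⁻¹)
    electrophile + target → side product (k = 0.300 M⁻¹ s⁻¹)

The neighbour flask charged with 0.020 M of free base, its other charges and its time as in Tuesday's, reckons to a line of 38.5 % and a count of 0.964, just under one. Computed, that flask lost 35.1 %, a count of 0.878, with 0.23 % of its free base left.

All runs stem from a simulated flask with made-up constants, and the scatter is random.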